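**Retrosynthetic overview**
- Fragransin B1 ⇒ its all-cis isomer. Both benzylic C–O bonds (C2–O, C5–O) are broken and re-made under acid, and the thermodynamic re-closure sets C2 and C5.
- All-cis oxolane ⇒ 2,5-diaryl-3,4-dimethylfuran. Syn-hydrogenation sets the cis C3/C4 methyl pair.
- Furan ⇒ 1,4-diketone by C–O ring closure (Paal–Knorr). This is the only ring built, and it is made once, before any stereocentre exists.
- 1,4-Diketone ⇒ two molecules of unprotected propiosyringone, joined C8–C8' by oxidative dimerisation of the phenoxide–enolate dianion (new step).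
- Propiosyringone ⇒ syringaldehyde + EtMgBr, with addition and oxidation in one flask.

Assumption: the SMILES is the (2S,3S,4R,5R) = (2R,3R,4S,5S) isomer, 2,3-trans-3,4-cis-4,5-trans with two identical aryl groups. It has a mirror plane (meso, achiral), so there is no enantiomer to select and only relative configuration must be controlled.

**Step 1**
Reactants: 1 syringaldehyde (4-hydroxy-3,5-dimethoxybenzaldehyde); 2 ethylmagnesium bromide
Product: 4 propiosyringone [1-(4-hydroxy-3,5-dimethoxyphenyl)propan-1-one], via bis(bromomagnesium) alkoxide-phenoxide 3 (not isolated)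
Conditions: EtMgBr (2.1 equiv), THF, 0 °C to rt; then 1,1'-(azodicarbonyl)dipiperidine (1.2 equiv), THF, 0 °C to rt; 1 M HCl work-up
Reagents that add atoms: ethylmagnesium bromide, CC[Mg]Br
Why: The first equivalent of Grignard reagent makes the phenoxide and the second adds to the aldehyde (Grignard 1,2-addition), after which the bromomagnesium alkoxide passes its carbinol hydride to the azodicarboxamide (Mukaiyama-type oxidation of a halomagnesium alkoxide), so the ketone forms in one flask and no stereocentre remains.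

**Step 2**
Reactants: 4 propiosyringone (two molecules)
Product: 7 4,4'-(3,4-dimethylfuran-2,5-diyl)bis(2,6-dimethoxyphenol), via dilithium phenoxide-enolate 5 (not isolated), via 1,4-diketone 6 (not isolated)
Conditions: commercial LiN(iPr)2 (2.2 equiv per 4), THF–DMPU, −78 to 0 °C; CuCl2 (1.1 equiv per 4), DMF, −78 °C to rt; 1 M HCl work-up; crude, HCl (cat.), MeOH, reflux, N2
Reagents that add atoms: none
Why: Proposed new method: a second equivalent of base converts the lithium phenoxide into a phenoxide–enolate dianion whose enolate end is by far the most easily oxidised site, so one-electron oxidation by divalent copper gives a radical with high spin density at C8 (the phenoxide oxygen is flanked by two methoxy groups and tied to lithium, as in the 8–8'-selective coupling of sinapyl-type phenoxyl radicals) that dimerises C8–C8' to the bis-phenoxide of the 1,4-diketone without O-protection, and acid then forms the ring C–O bond by Paal–Knorr cyclodehydration, which erases the uncontrolled C3/C4 configuration; the closest known reaction type is the CuCl2-mediated oxidative dimerisation of lithium enolates of O-alkylated aryl ketones followed by Paal–Knorr furan synthesis, not shown for a ketone carrying a free para-phenol.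

**Step 3**
Reactants: 7 4,4'-(3,4-dimethylfuran-2,5-diyl)bis(2,6-dimethoxyphenol)
Product: 8 all-cis 4,4'-[(2R,3S,4R,5S)-3,4-dimethyloxolane-2,5-diyl]bis(2,6-dimethoxyphenol) (meso)
Conditions: H2 (5 bar), 10% Pd/C, EtOAc–EtOH 1:1, rt, stopped at 2 equiv H2
Reagents that add atoms: none
Why: In this heterogeneous syn-hydrogenation the flat furan takes up all four hydrogens from the catalyst-bound face, so both aryl and both methyl groups end on the opposite face (all-cis), which fixes the cis-3,4-dimethyl relationship of the target.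

**Step 4**
Reactants: 8 all-cis 4,4'-[(2R,3S,4R,5S)-3,4-dimethyloxolane-2,5-diyl]bis(2,6-dimethoxyphenol)
Product: 9 fragransin B1 (meso 2,3-trans-3,4-cis-4,5-trans isomer)
Conditions: CF3CO2H (20 mol%), CH2Cl2, 0 °C to rt, 1–2 h
Reagents that add atoms: none
Why: In this acid-catalysed SN1-type epimerisation each benzylic C–O bond ionises reversibly to a 4-hydroxy-3,5-dimethoxybenzyl cation (a protonated p-quinone methide), the C–C bond rotates and the tethered hydroxyl re-closes the C–O bond, so relief of the four-fold cis strain puts each aryl group trans to its neighbouring methyl (C2 and C5 set thermodynamically) while C3 and C4 are untouched.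

**Compound list**
1 | syringaldehyde (4-hydroxy-3,5-dimethoxybenzaldehyde) | COc1cc(C=O)cc(OC)c1O | starting material
2 | ethylmagnesium bromide | CC[Mg]Br | starting material
3 | bis(bromomagnesium) salt of racemic 1-(4-hydroxy-3,5-dimethoxyphenyl)propan-1-ol (alkoxide and phenoxide) | CCC(O[Mg]Br)c1cc(OC)c(O[Mg]Br)c(OC)c1 | intermediate
4 | propiosyringone, 1-(4-hydroxy-3,5-dimethoxyphenyl)propan-1-one | CCC(=O)c1cc(OC)c(O)c(OC)c1 | intermediate
5 | dilithium (Z)-1-(3,5-dimethoxy-4-oxidophenyl)prop-1-en-1-olate | C/C=C(\[O-])c1cc(OC)c([O-])c(OC)c1.[Li+].[Li+] | intermediate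
6 | 1,4-bis(4-hydroxy-3,5-dimethoxyphenyl)-2,3-dimethylbutane-1,4-dione, mixture of meso and racemic diastereomers | COc1cc(C(=O)C(C)C(C)C(=O)c2cc(OC)c(O)c(OC)c2)cc(OC)c1O | intermediate
7 | 4,4'-(3,4-dimethylfuran-2,5-diyl)bis(2,6-dimethoxyphenol) | Cc1c(C)c(-c2cc(OC)c(O)c(OC)c2)oc1-c1cc(OC)c(O)c(OC)c1 | intermediate
8 | 4,4'-[(2R,3S,4R,5S)-3,4-dimethyloxolane-2,5-diyl]bis(2,6-dimethoxyphenol), all-cis, meso | COc1cc([C@@H]2O[C@H](c3cc(OC)c(O)c(OC)c3)[C@H](C)[C@@H]2C)cc(OC)c1O | intermediate
9 | fragransin B1, 4,4'-[(2R,3R,4S,5S)-3,4-dimethyloxolane-2,5-diyl]bis(2,6-dimethoxyphenol), 2,3-trans-3,4-cis-4,5-trans, meso | COc1cc([C@H]2O[C@@H](c3cc(OC)c(O)c(OC)c3)[C@H](C)[C@@H]2C)cc(OC)c1O | target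

**Total steps:** 4. **Longest linear sequence:** 4 (fully linear; 4 enters step 2 twice).

**Steps most likely to fail**

Step 2 (the proposed new step). The risks are:
- incomplete second deprotonation of the sparingly soluble lithium phenoxide;
- C8–O4' coupling or α-chlorination instead of C8–C8' coupling;
- over-oxidation of the electron-rich products.

The fallback uses known chemistry, sets out from 4 and rejoins the route at 8. BnBr and K2CO3 in DMF give 1-[4-(benzyloxy)-3,5-dimethoxyphenyl]propan-1-one F1. Its ordinary lithium enolate undergoes the established CuCl2 dimerisation to 1,4-bis[4-(benzyloxy)-3,5-dimethoxyphenyl]-2,3-dimethylbutane-1,4-dione F2. TsOH in hot toluene (Paal–Knorr) gives 2,5-bis[4-(benzyloxy)-3,5-dimethoxyphenyl]-3,4-dimethylfuran F3. H2 over Pd/C then saturates the furan and cleaves both benzyl ethers in one operation to give 8.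

Step 3. The risks are hydrogenolysis of the benzylic C–O bonds to the 1,4-diarylbutane and slow uptake at the tetrasubstituted furan.

The fallback abandons the furan, sets out from 6 and rejoins the route at 9. Step 2 is stopped before the acid treatment and 6 is isolated. The meso diastereomer (2R,3S)-1,4-bis(4-hydroxy-3,5-dimethoxyphenyl)-2,3-dimethylbutane-1,4-dione F4 is separated by crystallisation, and the racemic diastereomer is re-equilibrated with NaOMe in MeOH. LiAlH4 in THF gives (2R,3S)-1,4-bis(4-hydroxy-3,5-dimethoxyphenyl)-2,3-dimethylbutane-1,4-diol F5 as a mixture of carbinol epimers. CF3CO2H in CH2Cl2 cyclodehydrates F5 through the same benzylic cations, under thermodynamic control, directly to 9.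

Step 4. The risks are:
- capture of the ring-opened cation by the other electron-rich ring (aryltetralin formation);
- loss of H-3 to give a styrene, which would scramble C3/C4;
- stalling at the mono-epimer.

The fallback leaves the free-phenol quinone-methide manifold for the O-alkyl p-alkoxybenzyl cation manifold used for protected lignans of this class. It sets out from 8 and rejoins the route at 9. BnBr and K2CO3 in DMF give the all-cis (2R,3S,4R,5S)-2,5-bis[4-(benzyloxy)-3,5-dimethoxyphenyl]-3,4-dimethyloxolane F6. BF3·OEt2 in CH2Cl2 at −20 to 0 °C epimerises both benzylic centres to (2R,3R,4S,5S)-2,5-bis[4-(benzyloxy)-3,5-dimethoxyphenyl]-3,4-dimethyloxolane F7. H2 (1 bar) over Pd/C in EtOAc removes the benzyl groups to give 9.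

**Further compounds**
F1 | step 2 | 1-[4-(benzyloxy)-3,5-dimethoxyphenyl]propan-1-one | CCC(=O)c1cc(OC)c(OCc2ccccc2)c(OC)c1
F2 | step 2 | 1,4-bis[4-(benzyloxy)-3,5-dimethoxyphenyl]-2,3-dimethylbutane-1,4-dione, meso/racemic mixture | COc1cc(C(=O)C(C)C(C)C(=O)c2cc(OC)c(OCc3ccccc3)c(OC)c2)cc(OC)c1OCc1ccccc1
F3 | step 2 | 2,5-bis[4-(benzyloxy)-3,5-dimethoxyphenyl]-3,4-dimethylfuran | Cc1c(C)c(-c2cc(OC)c(OCc3ccccc3)c(OC)c2)oc1-c1cc(OC)c(OCc2ccccc2)c(OC)c1
F4 | step 3 | (2R,3S)-1,4-bis(4-hydroxy-3,5-dimethoxyphenyl)-2,3-dimethylbutane-1,4-dione (meso) | COc1cc(C(=O)[C@H](C)[C@H](C)C(=O)c2cc(OC)c(O)c(OC)c2)cc(OC)c1O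
F5 | step 3 | (2R,3S)-1,4-bis(4-hydroxy-3,5-dimethoxyphenyl)-2,3-dimethylbutane-1,4-diol, carbinol epimers | COc1cc(C(O)[C@H](C)[C@H](C)C(O)c2cc(OC)c(O)c(OC)c2)cc(OC)c1O
F6 | step 4 | (2R,3S,4R,5S)-2,5-bis[4-(benzyloxy)-3,5-dimethoxyphenyl]-3,4-dimethyloxolane, all-cis | COc1cc([C@@H]2O[C@H](c3cc(OC)c(OCc4ccccc4)c(OC)c3)[C@H](C)[C@@H]2C)cc(OC)c1OCc1ccccc1
F7 | step 4 | (2R,3R,4S,5S)-2,5-bis[4-(benzyloxy)-3,5-dimethoxyphenyl]-3,4-dimethyloxolane, trans-cis-trans | COc1cc([C@H]2O[C@@H](c3cc(OC)c(OCc4ccccc4)c(OC)c3)[C@H](C)[C@@H]2C)cc(OC)c1OCc1ccccc1
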